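**Plan**

- Ring numbering: O1, C2 (pentyl), C3 (acyloxy), C4 (CH2), C5 (side chain); C1′ is the side-chain carbinol carbon. The retrosynthesis cuts the ester C–O bond, then the two oxolane bonds C4–C3 and O1–C2 together, then the side-chain bond C2′–C3′.
- Enabling feature: O1–C5–C4, with C4 unsubstituted, is the open form of a terminal oxirane and becomes a β-oxido carbanion (1,3-C,O-dinucleophile) on reductive lithiation. C3(O)–C2(O1) is a vicinal dioxygen pair and corresponds to an α-chloro aldehyde (1,2-dielectrophile).
- Forward: the C8 chain is joined to a C2-symmetric diepoxide, the carbinol is masked, and an anionic (3+2) annulation with (2R)-2-chloroheptanal builds the only ring. Acylation and unmasking follow.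
- Stereochemistry: C5 and C1′ come from (2R,2′R)-2,2′-bioxirane. C2 comes from catalyst-controlled α-chlorination and is inverted in the ring closure. C3 comes from Cornforth-controlled 1,2-anti addition next to the chloride.

Key step: step 4

Remark: (2R,2′R)-2,2′-bioxirane is taken as a purchasable single enantiomer.
Remark: (2S,5S)-2,5-diphenylpyrrolidine is assumed to give the (R)-chloride (attack on the enamine face not shielded by phenyl); if the sense is the reverse, its mirror image is used.

**Step 1**
Reactants: 1 (2R,2′R)-2,2′-bioxirane; 2 8-bromooct-1-ene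
Product: 4 (1R)-1-[(2R)-oxiran-2-yl]dec-9-en-1-ol, via oct-7-en-1-ylmagnesium bromide 3 (not isolated)
Conditions: 2, Mg, THF, rt; then added slowly to 1 (3 equiv), CuI (10 mol %), THF, −40 to −20 °C; H2O
Reagents that add atoms: none
Why: Copper-catalysed Grignard opening of an epoxide is an SN2 attack at the unsubstituted CH2 terminus, and with the C2-symmetric diepoxide in excess only one oxirane should be opened, so both stereocentres (later C5 and C1′) are taken unchanged from the starting material.

**Step 2**
Reactants: 4 (1R)-1-[(2R)-oxiran-2-yl]dec-9-en-1-ol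
Product: 5 (2R)-2-[(1R)-1-(methoxymethoxy)dec-9-en-1-yl]oxirane
Conditions: MOMCl, i-Pr2NEt, CH2Cl2, 0 °C to rt
Reagents that add atoms: chloromethyl methyl ether (MOMCl), COCCl
Why: O-Alkylation of the secondary hydroxyl under amine base leaves the oxirane intact and gives an acetal protecting group that should survive radical-anion and organolithium conditions and cannot migrate to a neighbouring alkoxide as a silyl group would.

**Step 3**
Reactants: 6 heptanal
Product: 7 (2R)-2-chloroheptanal
Conditions: NCS, (2S,5S)-2,5-diphenylpyrrolidine (10 mol %), CH2Cl2, 0 °C to rt; pentane, filtration; used at once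
Reagents that add atoms: N-chlorosuccinimide (NCS), ClN1C(=O)CCC1=O
Why: Enamine organocatalysis: the C2-symmetric amine forms the E-enamine of heptanal with one face shielded by a phenyl group, so electrophilic chlorine should be delivered to the open face and the C2 stereocentre is set under catalyst control.

**Step 4**
Reactants: 5 (2R)-2-[(1R)-1-(methoxymethoxy)dec-9-en-1-yl]oxirane; 7 (2R)-2-chloroheptanal
Product: 10 (2S,3S,5R)-5-[(1R)-1-(methoxymethoxy)dec-9-en-1-yl]-2-pentyloxolan-3-ol, via β-lithio lithium alkoxide 8 (not isolated), via anti-chlorohydrin diol 9 (not isolated)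
Conditions: LiDBB (lithium 4,4′-di-tert-butylbiphenylide, 2.0 equiv), THF, −78 °C; then 7, −78 °C; then AcOH (2 equiv), MeOH–H2O, 100 °C, sealed tube
Reagents that add atoms: none
Why: Two-electron reductive cleavage of the oxirane of 5 by the arene radical anion should break the O–CH2 bond (the less substituted, primary carbanion is formed) and give 8, in which O1, C5 and C4 are already joined; the carbanion adds to the formyl carbon of 7 (C4–C3 bond) and, after protonation to 9, the C5 hydroxyl displaces the secondary chloride (O1–C2 bond), so the sequence is a formal anionic (3+2) annulation of a 1,3-C,O-dinucleophile with a 1,2-dielectrophile. The closest known reaction types are the addition of β-lithio alkoxides from reductive lithiation of epoxides to aldehydes, the addition of alkyllithium reagents to α-chloro aldehydes, and the thermal cyclisation of 4-chloro-1,3-diols to 3-hydroxyoxolanes. The oxolane ring closes in the 5-exo-tet mode. The new stereocentre C3 is controlled by the chlorine-bearing C2 through the Cornforth (polar Felkin–Anh) model, which leads to the 1,2-anti chlorohydrin (3S); C2 is fixed by SN2 inversion of the (R)-chloride to (2S); C5 is carried over from the epoxide, so the 2,3-cis-2,5-trans pattern follows from the two building blocks. The step needs addition to outrun enolisation of the α-chloro aldehyde, which low temperature and the absence of excess radical anion should secure, and it needs O1 and not the C3 oxygen to attack C2; the neutral acetate-buffered medium secures this, since a free hydroxyl closes the five-membered ring but not the strained oxirane, and the same buffer takes up the HCl and spares the MOM acetal.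

**Step 5**
Reactants: 10 (2S,3S,5R)-5-[(1R)-1-(methoxymethoxy)dec-9-en-1-yl]-2-pentyloxolan-3-ol; 11 hexadecanoyl chloride
Product: 12 (2S,3S,5R)-5-[(1R)-1-(methoxymethoxy)dec-9-en-1-yl]-2-pentyloxolan-3-yl hexadecanoate
Conditions: pyridine, DMAP (10 mol %), CH2Cl2, 0 °C to rt
Reagents that add atoms: none
Why: DMAP-catalysed acylation through the acylpyridinium ion should esterify the only free hydroxyl, at C3, with retention because the C3–O bond is not touched.

**Step 6**
Reactants: 12 (2S,3S,5R)-5-[(1R)-1-(methoxymethoxy)dec-9-en-1-yl]-2-pentyloxolan-3-yl hexadecanoate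
Product: 13 (2S,3S,5R)-5-[(1R)-1-hydroxydec-9-en-1-yl]-2-pentyloxolan-3-yl hexadecanoate
Conditions: Me2BBr, CH2Cl2, −78 °C; then aq NaHCO3, THF, rt
Reagents that add atoms: none
Why: The bromoborane coordinates the acetal oxygens and bromide attacks the O–CH2–O carbon at low temperature, conditions under which the ester, the oxolane ring and the terminal alkene should not react, and aqueous work-up frees the C1′ hydroxyl without touching a stereocentre.

**Compound list**

1 | (2R,2′R)-2,2′-bioxirane | C1[C@@H](O1)[C@H]1CO1 | starting material
2 | 8-bromooct-1-ene | C=CCCCCCCBr | starting material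
3 | oct-7-en-1-ylmagnesium bromide | C=CCCCCCC[Mg]Br | intermediate
4 | (1R)-1-[(2R)-oxiran-2-yl]dec-9-en-1-ol | C=CCCCCCCC[C@@H](O)[C@H]1CO1 | intermediate
5 | (2R)-2-[(1R)-1-(methoxymethoxy)dec-9-en-1-yl]oxirane | C=CCCCCCCC[C@@H](OCOC)[C@H]1CO1 | intermediate
6 | heptanal | CCCCCCC=O | starting material
7 | (2R)-2-chloroheptanal | O=C[C@@H](CCCCC)Cl | intermediate
8 | lithium (2R,3R)-1-lithio-3-(methoxymethoxy)dodec-11-en-2-olate | C=CCCCCCCC[C@@H](OCOC)[C@H](O[Li])C[Li] | intermediate
9 | (6R,7S,9R,10R)-6-chloro-10-(methoxymethoxy)nonadec-18-ene-7,9-diol | C=CCCCCCCC[C@@H](OCOC)[C@H](O)C[C@H](O)[C@@H](CCCCC)Cl | intermediate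
10 | (2S,3S,5R)-5-[(1R)-1-(methoxymethoxy)dec-9-en-1-yl]-2-pentyloxolan-3-ol | C=CCCCCCCC[C@@H](OCOC)[C@H]1C[C@H](O)[C@H](CCCCC)O1 | intermediate
11 | hexadecanoyl chloride | CCCCCCCCCCCCCCCC(=O)Cl | starting material
12 | (2S,3S,5R)-5-[(1R)-1-(methoxymethoxy)dec-9-en-1-yl]-2-pentyloxolan-3-yl hexadecanoate | C=CCCCCCCC[C@@H](OCOC)[C@H]1C[C@H](OC(=O)CCCCCCCCCCCCCCC)[C@H](CCCCC)O1 | intermediate
13 | (2S,3S,5R)-5-[(1R)-1-hydroxydec-9-en-1-yl]-2-pentyloxolan-3-yl hexadecanoate | C=CCCCCCCC[C@@H](O)[C@H]1C[C@H](OC(=O)CCCCCCCCCCCCCCC)[C@H](CCCCC)O1 | target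

**Step count**

Total: 6 steps. Longest linear sequence: 5 steps (1, 2, 4, 5, 6).

**Steps most likely to fail**

Step 4. The alkyllithium may act as a base towards the α-chloro aldehyde (enolisation and loss of configuration instead of addition), the dianion may lose lithium oxide by β-elimination, or the facial selectivity of the addition may be incomplete. The fallback sets out from 5 and 7 and comes back at 9. Hydride opening of 5 at the CH2 terminus (LiAlH4, THF, 0 °C) should give (2R,3R)-3-(methoxymethoxy)dodec-11-en-2-ol F1. Dess–Martin oxidation should give (3R)-3-(methoxymethoxy)dodec-11-en-2-one F2. F2 is added as its kinetic lithium enolate (LDA, THF, −78 °C) to 7, under the same Cornforth control, to give the anti aldol (6R,7S,10R)-6-chloro-7-hydroxy-10-(methoxymethoxy)nonadec-18-en-9-one F3. Narasaka–Prasad reduction (Et2BOMe, NaBH4, THF–MeOH, −78 °C) should set the 1,3-syn diol and give 9, now isolated, which is heated in MeOH–H2O as in step 4 to give 10.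

Step 3. The enantiopurity of the α-chloro aldehyde may erode through enolisation or enamine re-formation during and after chlorination, and a second chlorination may occur. The fallback sets out from 6 and comes back at 7. Chlorination is run under SOMO activation (imidazolidinone organocatalyst, LiCl as chloride source, Cu(OCOCF3)2 and Na2S2O8 as oxidant, MeCN–H2O), so that the C–Cl bond is formed from chloride and an enamine radical cation. Reduction in the same flask (NaBH4) should give the configurationally stable (2R)-2-chloroheptan-1-ol F4, which can be stored and assayed. Dess–Martin oxidation immediately before step 4 returns to 7.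

Step 1. The Grignard reagent may open the second oxirane as well (double alkylation), and halide may open the product epoxide. The fallback sets out from 3 and comes back at 4. Addition of 3 to acrolein (THF, −78 °C) should give racemic dodeca-1,11-dien-3-ol F5. Sharpless kinetic resolution (Ti(OiPr)4, L-(+)-diisopropyl tartrate, t-BuOOH, about 0.55 equiv, CH2Cl2, −20 °C) should convert the faster-reacting (S)-alcohol to the erythro epoxy alcohol (1S)-1-[(2R)-oxiran-2-yl]dec-9-en-1-ol F6 and leave the remote alkene untouched. Mitsunobu inversion at C1′ (4-nitrobenzoic acid, PPh3, DIAD, THF) should give (1R)-1-[(2R)-oxiran-2-yl]dec-9-en-1-yl 4-nitrobenzoate F7. Methanolysis (K2CO3, MeOH, 0 °C) gives 4.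

**Further compounds**

F1 | step 4 | (2R,3R)-3-(methoxymethoxy)dodec-11-en-2-ol | C=CCCCCCCC[C@@H](OCOC)[C@H](O)C
F2 | step 4 | (3R)-3-(methoxymethoxy)dodec-11-en-2-one | C=CCCCCCCC[C@@H](OCOC)C(C)=O
F3 | step 4 | (6R,7S,10R)-6-chloro-7-hydroxy-10-(methoxymethoxy)nonadec-18-en-9-one | C=CCCCCCCC[C@@H](OCOC)C(=O)C[C@H](O)[C@@H](CCCCC)Cl
F4 | step 3 | (2R)-2-chloroheptan-1-ol | OC[C@@H](CCCCC)Cl
F5 | step 1 | dodeca-1,11-dien-3-ol (racemic) | C=CCCCCCCCC(O)C=C
F6 | step 1 | (1S)-1-[(2R)-oxiran-2-yl]dec-9-en-1-ol | C=CCCCCCCC[C@H](O)[C@H]1CO1
F7 | step 1 | (1R)-1-[(2R)-oxiran-2-yl]dec-9-en-1-yl 4-nitrobenzoate | C=CCCCCCCC[C@@H](OC(=O)c1ccc(cc1)[N+](=O)[O-])[C@H]1CO1
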